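**Assumption:** the only stereo-element in licochalcone D is the E-enone C=C; there are no stereocenters. Commercial 4′-hydroxyacetophenone and 2,3,4-trihydroxybenzaldehyde are taken as available.

## Retrosynthesis
- The E-enone is disconnected by a Claisen–Schmidt (aldol condensation) into 3-prenyl-4-hydroxyacetophenone (3) and 3,4-protected 2-methoxy-benzaldehyde (8).
- Ketone 3 comes from ortho C-prenylation of 4-hydroxyacetophenone (1).
- Aldehyde 8 comes from 2,3,4-trihydroxybenzaldehyde (4): the 3,4-catechol is masked as a diphenylmethylene ketal, which leaves the chelated 2-OH free to be O-methylated.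
- No rings are built; the only new ring is the temporary ketal, which is removed in the last step, and the E-alkene forms under thermodynamic control.

## Route

**Step 1**
Reactants: 1 (4′-hydroxyacetophenone) + 2 (prenyl bromide, 1-bromo-3-methylbut-2-ene)
Product: 3 (1-[4-hydroxy-3-(3-methylbut-2-en-1-yl)phenyl]ethan-1-one)
Conditions: KOH (2 equiv), MeOH/H2O, 0 °C to rt, 12 h
Reagents that add atoms: prenyl bromide, CC(C)=CCBr
Why: In aqueous-alcoholic base the phenoxide O is H-bond solvated, so SN2 alkylation occurs at the ortho carbon (ortho C-alkylation of a phenoxide) with retention of the prenyl double bond. The para position is blocked, and there are no stereocenters.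

**Step 2**
Reactants: 4 (2,3,4-trihydroxybenzaldehyde) + 5 (dichlorodiphenylmethane)
Product: 6 (2-hydroxy-3,4-(diphenylmethylenedioxy)benzaldehyde, i.e. 2,2-diphenylbenzo[d][1,3]dioxole-4-hydroxy-5-carbaldehyde)
Conditions: Ph2CCl2, neat, 160–170 °C, 15 min (or MeCN, reflux)
Reagents that add atoms: Ph2CCl2, ClC(Cl)(c1ccccc1)c1ccccc1 (supplies the CPh2 ketal carbon)
Why: Ketalization at the free vicinal 3,4-diol is favored because the 2-OH is locked in a hydrogen bond with the CHO. This is a catechol diaryl-ketal protection and creates no stereocenter.

**Step 3**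
Reactants: 6 + 7 (iodomethane)
Product: 8 (2-methoxy-3,4-(diphenylmethylenedioxy)benzaldehyde)
Conditions: MeI, K2CO3, DMF, rt, 6 h
Reagents that add atoms: MeI, CI
Why: The only free phenol, the acidic chelated 2-OH, undergoes Williamson O-methylation. The ketal and aldehyde are unaffected.

**Step 4**
Reactants: 3 (ketone) + 8 (aldehyde)
Product: 9 ((E)-chalcone with the 3,4-diphenylmethylenedioxy-2-methoxyphenyl B-ring and the 4-hydroxy-3-prenylphenyl A-ring)
Conditions: KOH (4 equiv), EtOH/H2O, rt, 48 h, then aqueous HCl to pH 4
Reagents that add atoms: none (the base and acid are only catalytic or for workup, and water is lost in the condensation)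
Why: Claisen–Schmidt aldol condensation. Excess base deprotonates the free phenol and still enolizes the ketone, and E1cB dehydration gives the thermodynamically preferred E-enone, which sets the alkene geometry.

**Step 5**
Reactants: 9
Product: 10 (licochalcone D)
Conditions: TFA/H2O (9:1), CH2Cl2, 0 °C to rt, 2–4 h, then cold NaHCO3 workup
Reagents that add atoms: none (water supplies only the two phenolic H; its O ends up in the benzophenone by-product)
Why: Acid-catalyzed hydrolysis of the diaryl ketal releases the free catechol and Ph2C=O. The E-enone, the prenyl alkene and the OMe survive brief, cold, wet TFA, and no stereocenter is touched.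

## Compound list
1 | 4′-hydroxyacetophenone | CC(=O)c1ccc(O)cc1 | starting material
2 | prenyl bromide | CC(C)=CCBr | starting material
3 | 1-[4-hydroxy-3-(3-methylbut-2-enyl)phenyl]ethanone | CC(=O)c1ccc(O)c(CC=C(C)C)c1 | intermediate
4 | 2,3,4-trihydroxybenzaldehyde | O=Cc1ccc(O)c(O)c1O | starting material
5 | dichlorodiphenylmethane | ClC(Cl)(c1ccccc1)c1ccccc1 | starting material
6 | 2-hydroxy-3,4-(diphenylmethylenedioxy)benzaldehyde | O=Cc1ccc2OC(c3ccccc3)(c3ccccc3)Oc2c1O | intermediate
7 | iodomethane | CI | starting material
8 | 2-methoxy-3,4-(diphenylmethylenedioxy)benzaldehyde | O=Cc1ccc2OC(c3ccccc3)(c3ccccc3)Oc2c1OC | intermediate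
9 | (E)-protected chalcone | COc1c(/C=C/C(=O)c2ccc(O)c(CC=C(C)C)c2)ccc2OC(c3ccccc3)(c3ccccc3)Oc12 | intermediate
10 | licochalcone D | COc1c(/C=C/C(=O)c2ccc(O)c(CC=C(C)C)c2)ccc(O)c1O | target

**Total steps:** 5
**Longest linear sequence:** 4 steps (4 → 6 → 8 → 9 → 10). The ketone branch is 1 step, 1 → 3.

## Three steps most likely to fail
1. **Step 1, ortho C-prenylation.** Expect modest yield, with O-prenyl ether and 3,5-diprenyl by-products. Fallback: O-allylate 1, then Claisen rearrangement (about 200 °C) to the 3-allyl-4-hydroxyacetophenone, then cross-metathesis with 2-methyl-2-butene (Grubbs II) to install the prenyl group.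
2. **Step 5, ketal removal.** Acid may cyclize the o-prenylphenol to a chromane or hydrate the prenyl alkene. Fallback: protect the 3,4-diol as bis-allyl ethers instead of the ketal, and remove them at the end with Pd(PPh3)4/K2CO3 in MeOH. This is neutral to basic and leaves the prenyl group intact.
3. **Step 2, regioselective 3,4-ketalization.** A 2,3-ketal or a mixture may form. Fallback: protect the 3,4-OH groups with MOMCl/iPr2NEt (2.2 equiv), leaving the chelated 2-OH free, then methylate and condense as before. Remove the MOM groups at the end with mild acid (e.g. PPTS or dilute HCl in MeOH).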